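1. The ratio of reagent to substrate charged is what I carry through this decision. I take one reagent per product, so c(reagent) / (c(left-handed substrate) + c(right-handed substrate)) gives the product a flask can make before its reagent is gone, in percent of substrate charged. Grey, green, violet and red each stand at 55.0 %: this is the reagent ceiling, with reagent as the limiting reagent.

| setting | east | north-west | south-west | grey | green | violet | red |
|---|---|---|---|---|---|---|---|
| left-handed substrate | 0.050 M | 0.050 M | 0.050 M | 0.050 M | 0.050 M | 0.050 M | 0.050 M |
| right-handed substrate | 0.050 M | 0.050 M | 0.050 M | 0.050 M | 0.050 M | 0.050 M | 0.050 M |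
| reagent | 0.037 M | 0.083 M | 0.055 M | 0.0550 M | 0.0550 M | 0.0550 M | 0.0550 M |
| free catalyst | 2.5 mM | 2.5 mM | 2.5 mM | 2.5 mM | 2.5 mM | 2.5 mM | 2.5 mM |
| impurity | 1.4 mM | 1.4 mM | 2.1 mM | 1.4 mM | 1.4 mM | 1.4 mM | 1.4 mM |
| temperature | 10 °C | 38 °C | 10 °C | 15 °C | 60 °C | 30 °C | 45 °C |
| remark | run made earlier | run made earlier | run made earlier |  |  |  |  |
| time |  |  |  | 8.0 h | 8.0 h | 8.0 h | 8.0 h |

| run | time / h | left-handed product / % | right-handed product / % |
|---|---|---|---|
| east | 0.667 | 3.5 | 0 |
| east | 2.00 | 8.8 | 1.0 |
| east | 3.00 | 10.9 | 3.0 |
| east | 5.00 | 15.1 | 2.9 |
| east | 8.00 | 19.1 | 4.0 |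
| east | 10.0 | 18.5 | 4.7 |
| north-west | 0.200 | 9.7 | 3.1 |
| north-west | 0.667 | 20.9 | 5.5 |
| north-west | 1.00 | 25.8 | 9.4 |
| north-west | 1.50 | 29.8 | 11.9 |
| north-west | 2.50 | 34.6 | 13.8 |
| north-west | 3.00 | 37.3 | 14.1 |
| south-west | 2.00 | 11.9 | 2.4 |
| south-west | 4.00 | 18.7 | 5.1 |
| south-west | 6.00 | 21.7 | 5.0 |
| south-west | 8.00 | 21.6 | 5.3 |
| south-west | 10.0 | 24.1 | 7.8 |

(readings scatter by 1 percentage point)

1. the flask with the highest share of left-handed product in all that became left-handed product or right-handed product ("all alike" if they lie within 1.5 percentage points) (grey / green / violet / red / all alike)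
2. share of left-handed product in all that became left-handed product or right-handed product, grey
3. share of left-handed product in all that became left-handed product or right-handed product, green
4. share of left-handed product in all that became left-handed product or right-handed product, violet
5. share of left-handed product in all that became left-handed product or right-handed product, red

- free catalyst is single-handed; left-handed substrate and right-handed substrate are mirror images of each other, charged as a racemate, each of them at the stated concentration
- the analysis behind the earlier runs scatters by 1 percentage point, standard deviation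

2. The decision: which flask do I run first for the highest share of left-handed product?

3. South-west has grey's reagent charge, but it stands at 10 °C with more impurity. At 8.00 h it reads 26.9 % product, with a share of 80.3 %. So I expect grey, at 15 °C, to stay under its ceiling with a share near that reading.

4. North-west, at 38 °C, reads 51.4 % product at 3.00 h, and its share of 72.6 % is lower than south-west's. The two runs differ in reagent and impurity as well, so I read this gap as a direction for temperature, not as a size. Red and green are hotter still, so I expect them to come close to 55.0 % within 8.0 h, with lower shares.

5. So my reckoning says run grey, with the charge unchanged.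

6. The forecast agrees: grey highest, with grey 78 %, violet 74 %, red 70 % and green 67 %, the hottest flask “the last being reagent-limited”.

7. The flasks give grey 79.1 %, violet 74.5 %, red 70.4 % and green 67.6 %. So grey is highest, in the forecast's order, and grey is the flask I run.

    reagent + free catalyst + left-handed substrate → free catalyst + left-handed product (k = 19000 /M²/h, Ea = 40.0 kJ/mol)
    reagent + free catalyst + right-handed substrate → free catalyst + right-handed product (k = 6200 /M²/h, Ea = 49.0 kJ/mol)
    free catalyst + impurity → spent catalyst (k = 3800 /M/h, Ea = 50.0 kJ/mol)
    (constants at 60 °C)

8. At 8.00 h green holds 54.6 % product with 0.679 % of its reagent left, level with its ceiling of 55.0 %, while grey holds less, 34.6 %. A neighbour of green, like green but charged with 0.022 M of reagent, has a ceiling of 22.0 %. That neighbour holds 22.0 % product with 0.0186 % of its reagent left, and 44.1 % of the two substrates charged together stays as right-handed substrate. Its share of left-handed product is 73.0 %, higher than green's 67.6 %.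

The data come from a simulation for an exercise; scatter was added.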